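## Retrosynthetic overview

1. The hydroperoxide comes last, by a Schenck ene reaction on a homoprenyl (4-methylpent-3-enyl) side chain; the (Z)-enol ester comes from ruthenium-catalysed anti-Markovnikov addition of 3-methylbut-2-enoic acid to a C6 ethynyl group.
2. The C5 quaternary centre is disconnected by 1,6-conjugate addition of a homoprenyl copper reagent to a 5-methylcyclohepta-2,4-dienone, anti to the C6 alkynyl group.
3. Key step: the seven-membered ring (the only ring of the target) is made in one operation from two acyclic partners, a siloxyvinyl diazoacetate and a 3-methyl-1,3-dien-5-yne. Catalytic asymmetric cyclopropanation gives a transient three-membered ring first; its divinylcyclopropane Cope ring expansion gives the seven-membered ring second, forming C2–C3 and C6–C7 and setting the cis C6/C7 pair.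
4. The diazo partner comes from methyl levulinate (masked 2-oxopropyl arm; the ester carbon becomes CH2OH). The dienyne comes from 3-(triisopropylsilyl)prop-2-ynal by two Wittig reactions.

Ring locants in all names follow the target: C1 = ring C=O, C2 = C bearing CH2OH, C3 = CH, C4 = CH2, C5 = quaternary C, C6 = CH bearing the enol ester arm, C7 = CH bearing the 2-oxopropyl arm.

Assumption: Rh2(R-PTAD)4, dirhodium tetrakis[(R)-(1-adamantyl)(phthalimido)acetate], is taken to give the enantiomer drawn in step 7, by analogy with related donor/acceptor carbenoid cyclopropanations; if the antipode forms, Rh2(S-PTAD)4 is used and nothing else changes.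

## Route

Step 1
Reactants: 1 methyl levulinate (methyl 4-oxopentanoate)
Product: 2 methyl 3-(2-methyl-1,3-dioxolan-2-yl)propanoate
Conditions: HOCH2CH2OH (1.5 equiv), p-TsOH·H2O (1 mol %), toluene, reflux, Dean–Stark
Reagents that add atoms: ethylene glycol, OCCO
Why: Acid-catalysed ketalisation with azeotropic removal of water masks the methyl ketone (the future 2-oxopropyl C=O) so that only the ester reacts in step 2.

Step 2
Reactants: 2 methyl 3-(2-methyl-1,3-dioxolan-2-yl)propanoate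
Product: 3 methyl 5-(2-methyl-1,3-dioxolan-2-yl)-3-oxopentanoate
Conditions: MeOAc (2.2 equiv), LiN(i-Pr)2 (2.2 equiv), THF, −78 °C; then 2, −78 → 0 °C; aq NH4Cl
Reagents that add atoms: methyl acetate, COC(C)=O
Why: Crossed Claisen condensation; the preformed lithium enolate of methyl acetate acylates on ester 2 and the second equivalent stores the β-keto ester as its enolate, which stops over-addition.

Step 3
Reactants: 3 methyl 5-(2-methyl-1,3-dioxolan-2-yl)-3-oxopentanoate
Product: 4 methyl 2-diazo-5-(2-methyl-1,3-dioxolan-2-yl)-3-oxopentanoate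
Conditions: 4-acetamidobenzenesulfonyl azide (1.1 equiv), Et3N, MeCN, 0 °C → rt
Reagents that add atoms: 4-acetamidobenzenesulfonyl azide, CC(=O)Nc1ccc(cc1)S(=O)(=O)N=[N+]=[N-]
Why: Regitz diazo transfer to the doubly activated methylene of a β-keto ester is fast and high-yielding under mild base.

Step 4
Reactants: 4 methyl 2-diazo-5-(2-methyl-1,3-dioxolan-2-yl)-3-oxopentanoate
Product: 5 methyl (3Z)-3-[(tert-butyldimethylsilyl)oxy]-2-diazo-5-(2-methyl-1,3-dioxolan-2-yl)pent-3-enoate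
Conditions: TBSOTf (1.1 equiv), Et3N (1.5 equiv), CH2Cl2, 0 °C
Reagents that add atoms: tert-butyldimethylsilyl trifluoromethanesulfonate, CC(C)(C)[Si](C)(C)OS(=O)(=O)C(F)(F)F
Why: Soft enolisation and O-silylation of the diazo keto ester gives the (Z)-silyl enol ether (silyloxy and side chain cis), so the side chain points away from the future carbenoid carbon and cannot react with it intramolecularly.

Step 5
Reactants: 6 3-(triisopropylsilyl)prop-2-ynal; 7 2-(triphenyl-λ5-phosphanylidene)propanal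
Product: 8 (2E)-2-methyl-5-(triisopropylsilyl)pent-2-en-4-ynal
Conditions: CH2Cl2, rt, 12 h
Reagents that add atoms: none
Why: Wittig olefination with a stabilised ylide reacts only at the aldehyde and is E-selective, placing the alkynyl group trans to the formyl group.

Step 6
Reactants: 8 (2E)-2-methyl-5-(triisopropylsilyl)pent-2-en-4-ynal
Product: 9 (3E)-4-methyl-1-(triisopropylsilyl)hexa-3,5-dien-1-yne
Conditions: Ph3PCH3Br (1.3 equiv), KOt-Bu (1.25 equiv), THF, 0 °C → rt
Reagents that add atoms: methyltriphenylphosphonium bromide, C[P+](c1ccccc1)(c1ccccc1)c1ccccc1.[Br-]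
Why: Wittig methylenation converts the enal into the terminal diene without touching the geometry of the trisubstituted alkene.

Step 7
Reactants: 5 methyl (3Z)-3-[(tert-butyldimethylsilyl)oxy]-2-diazo-5-(2-methyl-1,3-dioxolan-2-yl)pent-3-enoate; 9 (3E)-4-methyl-1-(triisopropylsilyl)hexa-3,5-dien-1-yne
Product: 11 methyl (6S,7R)-1-[(tert-butyldimethylsilyl)oxy]-5-methyl-7-[(2-methyl-1,3-dioxolan-2-yl)methyl]-6-[(triisopropylsilyl)ethynyl]cyclohepta-1,4-diene-2-carboxylate, via cis-divinylcyclopropane 10 (not isolated)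
Conditions: Rh2(R-PTAD)4 (1 mol %), 9 (1.5 equiv), hexanes, −26 °C → rt, 5 added over 2 h; then 40 °C, 1 h
Reagents that add atoms: none
Why: Davies tandem cyclopropanation/Cope rearrangement (formal [4+3] cycloaddition): the chiral dirhodium donor/acceptor carbenoid cyclopropanates the terminal vinyl group of 9 enantioselectively to the cis-divinylcyclopropane, and its boat-type Cope rearrangement with both terminal substituents E forms the C6–C7 bond with the two substituents cis, so the catalyst sets the absolute and the pericyclic step the relative configuration at C6 and C7.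

Step 8
Reactants: 11 methyl (6S,7R)-1-[(tert-butyldimethylsilyl)oxy]-5-methyl-7-[(2-methyl-1,3-dioxolan-2-yl)methyl]-6-[(triisopropylsilyl)ethynyl]cyclohepta-1,4-diene-2-carboxylate
Product: 12 {(6S,7R)-1-[(tert-butyldimethylsilyl)oxy]-5-methyl-7-[(2-methyl-1,3-dioxolan-2-yl)methyl]-6-[(triisopropylsilyl)ethynyl]cyclohepta-1,4-dien-2-yl}methanol
Conditions: i-Bu2AlH (2.5 equiv), CH2Cl2, −78 °C; aq KNaC4H4O6 (potassium sodium tartrate) work-up; crude product used directly
Reagents that add atoms: none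
Why: Hydride 1,2-reduction of the β-siloxy acrylate ester gives the allylic alcohol (the future CH2OH) while the silyl enol ether keeps the C1 ketone masked.

Step 9
Reactants: 12 {(6S,7R)-1-[(tert-butyldimethylsilyl)oxy]-5-methyl-7-[(2-methyl-1,3-dioxolan-2-yl)methyl]-6-[(triisopropylsilyl)ethynyl]cyclohepta-1,4-dien-2-yl}methanol
Product: 13 (6S,7R)-1-[(tert-butyldimethylsilyl)oxy]-2-{[(tert-butyldimethylsilyl)oxy]methyl}-5-methyl-7-[(2-methyl-1,3-dioxolan-2-yl)methyl]-6-[(triisopropylsilyl)ethynyl]cyclohepta-1,4-diene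
Conditions: TBSCl (1.3 equiv), imidazole (2.5 equiv), DMF, 0 °C → rt
Reagents that add atoms: tert-butyldimethylsilyl chloride, CC(C)(C)[Si](C)(C)Cl
Why: Silylation under basic conditions protects the acid-labile allylic alcohol as a non-leaving silyl ether before the oxidation and organometallic steps.

Step 10
Reactants: 13 (6S,7R)-1-[(tert-butyldimethylsilyl)oxy]-2-{[(tert-butyldimethylsilyl)oxy]methyl}-5-methyl-7-[(2-methyl-1,3-dioxolan-2-yl)methyl]-6-[(triisopropylsilyl)ethynyl]cyclohepta-1,4-diene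
Product: 14 (6S,7R)-2-{[(tert-butyldimethylsilyl)oxy]methyl}-5-methyl-7-[(2-methyl-1,3-dioxolan-2-yl)methyl]-6-[(triisopropylsilyl)ethynyl]cyclohepta-2,4-dien-1-one
Conditions: DDQ (1.1 equiv), 2,6-lutidine (2 equiv), CH2Cl2, 0 °C, 30 min
Reagents that add atoms: none
Why: DDQ oxidation of a silyl enol ether: hydride abstraction from the doubly allylic C3–H2 (far more hydridic than the silyl-ether CH2) gives a siloxy-stabilised pentadienyl cation that loses the silyl group to give the linearly conjugated 2,4-dienone.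

Step 11
Reactants: 14 (6S,7R)-2-{[(tert-butyldimethylsilyl)oxy]methyl}-5-methyl-7-[(2-methyl-1,3-dioxolan-2-yl)methyl]-6-[(triisopropylsilyl)ethynyl]cyclohepta-2,4-dien-1-one; 15 5-bromo-2-methylpent-2-ene
Product: 18 (5S,6S,7R)-2-{[(tert-butyldimethylsilyl)oxy]methyl}-5-methyl-5-(4-methylpent-3-en-1-yl)-7-[(2-methyl-1,3-dioxolan-2-yl)methyl]-6-[(triisopropylsilyl)ethynyl]cyclohept-2-en-1-one, via (4-methylpent-3-en-1-yl)magnesium bromide 16 (not isolated), via deconjugated cyclohept-3-enone 17 (not isolated)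
Conditions: 15, Mg, THF, rt; then CuBr·SMe2 (30 mol %), 14, THF, −78 → −30 °C; AcOH, −78 °C; then DBU (0.3 equiv), CH2Cl2, rt
Reagents that add atoms: none
Why: Copper-catalysed 1,6-conjugate addition of a Grignard reagent (no silyl chloride or Lewis acid, which would favour 1,4-addition): A(1,2) strain with the C5 methyl holds the C6 alkynyl group pseudoaxial, so the copper reagent attacks C5 anti to it and the methyl ends cis to the alkynyl group; kinetic α-protonation and base-mediated isomerisation then move the double bond into conjugation.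

Step 12
Reactants: 18 (5S,6S,7R)-2-{[(tert-butyldimethylsilyl)oxy]methyl}-5-methyl-5-(4-methylpent-3-en-1-yl)-7-[(2-methyl-1,3-dioxolan-2-yl)methyl]-6-[(triisopropylsilyl)ethynyl]cyclohept-2-en-1-one
Product: 20 (5S,6S,7R)-6-ethynyl-2-(hydroxymethyl)-5-methyl-5-(4-methylpent-3-en-1-yl)-7-(2-oxopropyl)cyclohept-2-en-1-one, via dioxolane ynol 19 (not isolated)
Conditions: Bu4NF·3H2O (3 equiv), THF, 0 °C → rt; then 1 M aq HCl, rt, 2 h
Reagents that add atoms: water, O
Why: Fluoride-mediated protodesilylation cleaves the alkynyl C–Si and the O–Si bonds while the ketal still blocks aldol chemistry of the 1,4-diketone, and dilute acid then hydrolyses the dioxolane.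

Step 13
Reactants: 20 (5S,6S,7R)-6-ethynyl-2-(hydroxymethyl)-5-methyl-5-(4-methylpent-3-en-1-yl)-7-(2-oxopropyl)cyclohept-2-en-1-one; 21 3-methylbut-2-enoic acid
Product: 22 (5S,6S,7R)-2-(hydroxymethyl)-5-methyl-5-(4-methylpent-3-en-1-yl)-6-{(Z)-2-[(3-methylbut-2-enoyl)oxy]ethenyl}-7-(2-oxopropyl)cyclohept-2-en-1-one
Conditions: Ru(η3-2-methylallyl)2(dppb) (3 mol %; dppb = Ph2P(CH2)4PPh2), 21 (1.2 equiv), toluene, 65 °C
Reagents that add atoms: none
Why: Ruthenium-catalysed anti-Markovnikov hydro-oxycarbonylation of a terminal alkyne: the carboxylate adds to the terminal carbon of a ruthenium vinylidene and protonolysis gives the (Z)-enol ester, leaving ketones and other alkenes untouched.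

Step 14
Reactants: 22 (5S,6S,7R)-2-(hydroxymethyl)-5-methyl-5-(4-methylpent-3-en-1-yl)-6-{(Z)-2-[(3-methylbut-2-enoyl)oxy]ethenyl}-7-(2-oxopropyl)cyclohept-2-en-1-one
Product: 23 (5S,6S,7R)-5-[(2E)-4-hydroperoxy-4-methylpent-2-en-1-yl]-2-(hydroxymethyl)-5-methyl-6-{(Z)-2-[(3-methylbut-2-enoyl)oxy]ethenyl}-7-(2-oxopropyl)cyclohept-2-en-1-one (CNP0283385.3)
Conditions: O2, tetraphenylporphyrin (1 mol %), hν (white LED), CH2Cl2, −20 °C; chromatography
Reagents that add atoms: dioxygen, O=O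
Why: Schenck ene reaction: singlet oxygen reacts only with the electron-rich trisubstituted alkene, and abstraction of the allylic CH2 hydrogen gives the (E)-tertiary allylic hydroperoxide (about half of the material; the isopropenyl secondary hydroperoxide regioisomer is separated), with no stereocentre created or disturbed.

## Compound list

1 | methyl levulinate (methyl 4-oxopentanoate) | COC(=O)CCC(C)=O | starting material
2 | methyl 3-(2-methyl-1,3-dioxolan-2-yl)propanoate | COC(=O)CCC1(C)OCCO1 | intermediate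
3 | methyl 5-(2-methyl-1,3-dioxolan-2-yl)-3-oxopentanoate | COC(=O)CC(=O)CCC1(C)OCCO1 | intermediate
4 | methyl 2-diazo-5-(2-methyl-1,3-dioxolan-2-yl)-3-oxopentanoate | COC(=O)C(=[N+]=[N-])C(=O)CCC1(C)OCCO1 | intermediate
5 | methyl (3Z)-3-[(tert-butyldimethylsilyl)oxy]-2-diazo-5-(2-methyl-1,3-dioxolan-2-yl)pent-3-enoate | COC(=O)C(=[N+]=[N-])/C(O[Si](C)(C)C(C)(C)C)=C/CC1(C)OCCO1 | intermediate
6 | 3-(triisopropylsilyl)prop-2-ynal | O=CC#C[Si](C(C)C)(C(C)C)C(C)C | starting material
7 | 2-(triphenyl-λ5-phosphanylidene)propanal | CC(C=O)=P(c1ccccc1)(c1ccccc1)c1ccccc1 | starting material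
8 | (2E)-2-methyl-5-(triisopropylsilyl)pent-2-en-4-ynal | O=C/C(C)=C/C#C[Si](C(C)C)(C(C)C)C(C)C | intermediate
9 | (3E)-4-methyl-1-(triisopropylsilyl)hexa-3,5-dien-1-yne | C=C/C(C)=C/C#C[Si](C(C)C)(C(C)C)C(C)C | intermediate
10 | methyl (1S,2R)-1-{(1Z)-1-[(tert-butyldimethylsilyl)oxy]-3-(2-methyl-1,3-dioxolan-2-yl)prop-1-en-1-yl}-2-[(2E)-5-(triisopropylsilyl)pent-2-en-4-yn-2-yl]cyclopropane-1-carboxylate (alkenyl groups cis) | COC(=O)[C@@]1(/C(O[Si](C)(C)C(C)(C)C)=C/CC2(C)OCCO2)C[C@@H]1/C(C)=C/C#C[Si](C(C)C)(C(C)C)C(C)C | intermediate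
11 | methyl (6S,7R)-1-[(tert-butyldimethylsilyl)oxy]-5-methyl-7-[(2-methyl-1,3-dioxolan-2-yl)methyl]-6-[(triisopropylsilyl)ethynyl]cyclohepta-1,4-diene-2-carboxylate (6,7-cis) | CC2(OCCO2)C[C@H]1C(O[Si](C)(C)C(C)(C)C)=C(C(=O)OC)CC=C(C)[C@H]1C#C[Si](C(C)C)(C(C)C)C(C)C | intermediate
12 | {(6S,7R)-1-[(tert-butyldimethylsilyl)oxy]-5-methyl-7-[(2-methyl-1,3-dioxolan-2-yl)methyl]-6-[(triisopropylsilyl)ethynyl]cyclohepta-1,4-dien-2-yl}methanol | CC2(OCCO2)C[C@H]1C(O[Si](C)(C)C(C)(C)C)=C(CO)CC=C(C)[C@H]1C#C[Si](C(C)C)(C(C)C)C(C)C | intermediate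
13 | (6S,7R)-1-[(tert-butyldimethylsilyl)oxy]-2-{[(tert-butyldimethylsilyl)oxy]methyl}-5-methyl-7-[(2-methyl-1,3-dioxolan-2-yl)methyl]-6-[(triisopropylsilyl)ethynyl]cyclohepta-1,4-diene | CC2(OCCO2)C[C@H]1C(O[Si](C)(C)C(C)(C)C)=C(CO[Si](C)(C)C(C)(C)C)CC=C(C)[C@H]1C#C[Si](C(C)C)(C(C)C)C(C)C | intermediate
14 | (6S,7R)-2-{[(tert-butyldimethylsilyl)oxy]methyl}-5-methyl-7-[(2-methyl-1,3-dioxolan-2-yl)methyl]-6-[(triisopropylsilyl)ethynyl]cyclohepta-2,4-dien-1-one | CC2(OCCO2)C[C@H]1C(=O)C(CO[Si](C)(C)C(C)(C)C)=CC=C(C)[C@H]1C#C[Si](C(C)C)(C(C)C)C(C)C | intermediate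
15 | 5-bromo-2-methylpent-2-ene | CC(C)=CCCBr | starting material
16 | (4-methylpent-3-en-1-yl)magnesium bromide | CC(C)=CCC[Mg]Br | intermediate
17 | (5S,6S,7R)-2-{[(tert-butyldimethylsilyl)oxy]methyl}-5-methyl-5-(4-methylpent-3-en-1-yl)-7-[(2-methyl-1,3-dioxolan-2-yl)methyl]-6-[(triisopropylsilyl)ethynyl]cyclohept-3-en-1-one (C2 epimers) | CC2(OCCO2)C[C@H]1C(=O)C(CO[Si](C)(C)C(C)(C)C)C=C[C@](C)(CCC=C(C)C)[C@H]1C#C[Si](C(C)C)(C(C)C)C(C)C | intermediate
18 | (5S,6S,7R)-2-{[(tert-butyldimethylsilyl)oxy]methyl}-5-methyl-5-(4-methylpent-3-en-1-yl)-7-[(2-methyl-1,3-dioxolan-2-yl)methyl]-6-[(triisopropylsilyl)ethynyl]cyclohept-2-en-1-one | CC2(OCCO2)C[C@H]1C(=O)C(CO[Si](C)(C)C(C)(C)C)=CC[C@](C)(CCC=C(C)C)[C@H]1C#C[Si](C(C)C)(C(C)C)C(C)C | intermediate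
19 | (5S,6S,7R)-6-ethynyl-2-(hydroxymethyl)-5-methyl-5-(4-methylpent-3-en-1-yl)-7-[(2-methyl-1,3-dioxolan-2-yl)methyl]cyclohept-2-en-1-one | CC2(OCCO2)C[C@H]1C(=O)C(CO)=CC[C@](C)(CCC=C(C)C)[C@H]1C#C | intermediate
20 | (5S,6S,7R)-6-ethynyl-2-(hydroxymethyl)-5-methyl-5-(4-methylpent-3-en-1-yl)-7-(2-oxopropyl)cyclohept-2-en-1-one | CC(=O)C[C@H]1C(=O)C(CO)=CC[C@](C)(CCC=C(C)C)[C@H]1C#C | intermediate
21 | 3-methylbut-2-enoic acid | CC(C)=CC(=O)O | starting material
22 | (5S,6S,7R)-2-(hydroxymethyl)-5-methyl-5-(4-methylpent-3-en-1-yl)-6-{(Z)-2-[(3-methylbut-2-enoyl)oxy]ethenyl}-7-(2-oxopropyl)cyclohept-2-en-1-one | CC(=O)C[C@H]1C(=O)C(CO)=CC[C@](C)(CCC=C(C)C)[C@H]1/C=C\OC(=O)C=C(C)C | intermediate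
23 | (5S,6S,7R)-5-[(2E)-4-hydroperoxy-4-methylpent-2-en-1-yl]-2-(hydroxymethyl)-5-methyl-6-{(Z)-2-[(3-methylbut-2-enoyl)oxy]ethenyl}-7-(2-oxopropyl)cyclohept-2-en-1-one | CC(=O)C[C@H]1C(=O)C(CO)=CC[C@](C)(C/C=C/C(C)(C)OO)[C@H]1/C=C\OC(=O)C=C(C)C | target

## Step count and risk

Total steps: 14. Longest linear sequence: 12 steps (steps 1–4 and 7–14, from methyl levulinate); the dienyne branch (steps 5–6) joins at step 7.

Steps most likely to fail:

Step 11 (1,6-addition that makes the C5 quaternary centre). The δ-carbon is fully substituted, so 1,4-addition at C3 or simple enolisation could win. The fallback abandons the dienone and makes the C5–C bond by a radical hydroalkylation; it sets out from 13 and comes back at 18, bypassing steps 10 and 11. Hydrogen-atom transfer from an iron hydride (Fe(acac)3, PhSiH3, EtOH, 60 °C) to the trisubstituted C4=C5 alkene of 13 gives the tertiary C5 radical. This adds to acrolein anti to the C6 alkynyl group (reductive olefin coupling of Giese type) and gives the C5 propanal adduct F5. Wittig reaction with Ph3P=C(CH3)2 gives the homoprenyl bis-silyl cycloheptene F6. Saegusa–Ito oxidation of its silyl enol ether (Pd(OAc)2, MeCN, 40 °C) then introduces the C2=C3 double bond and gives 18.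

Step 7 (key [4+3] step). A 4-substituted siloxyvinyl carbenoid and a trisubstituted dienyne are both more hindered than the usual partners, so the enantioselectivity or chemoselectivity may be poor under catalyst control. The fallback moves the stereocontrol to a covalently bound auxiliary; it sets out from 3 and comes back at 12. DMAP-catalysed transesterification of 3 with (R)-pantolactone (toluene, reflux) gives the (R)-pantolactonyl keto ester F1. Diazo transfer gives the (R)-pantolactonyl diazo keto ester F2, and TBSOTf/Et3N gives the (R)-pantolactonyl (Z)-siloxyvinyl diazoacetate F3. Decomposition of F3 with achiral Rh2(O2CC7H15)4 in the presence of 9 runs the same cyclopropanation/Cope sequence, with the face chosen by the auxiliary, and gives the (R)-pantolactonyl cycloheptadienecarboxylate F4. Reduction of F4 with i-Bu2AlH removes the auxiliary and gives 12. If the auxiliary induces the opposite sense, (S)-pantolactone is used.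

Step 13 (Z-selective enol ester formation). The alkyne sits on a hindered carbon next to the quaternary centre, and a free allylic alcohol is present, so vinylidene formation may be slow or the Z/E ratio poor. The fallback builds the C–O bond by cross-coupling on a preformed (Z)-alkenyl boron compound; it sets out from 20 and comes back at 22. Rhodium-catalysed trans-hydroboration of 20 with pinacolborane ([Rh(cod)Cl]2, P(i-Pr)3, Et3N, cyclohexane, rt) gives the (Z)-alkenyl pinacolboronate F7. KHF2 converts it into the potassium (Z)-alkenyltrifluoroborate F8. Copper-catalysed oxidative C–O coupling with 21 (CuBr, DMAP, O2, 4 Å sieves), which retains the olefin geometry, then gives 22.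

Further compounds
F1 | step 7 | (3R)-4,4-dimethyl-2-oxooxolan-3-yl 5-(2-methyl-1,3-dioxolan-2-yl)-3-oxopentanoate | CC1(C)COC(=O)[C@@H]1OC(=O)CC(=O)CCC2(C)OCCO2
F2 | step 7 | (3R)-4,4-dimethyl-2-oxooxolan-3-yl 2-diazo-5-(2-methyl-1,3-dioxolan-2-yl)-3-oxopentanoate | CC1(C)COC(=O)[C@@H]1OC(=O)C(=[N+]=[N-])C(=O)CCC2(C)OCCO2
F3 | step 7 | (3R)-4,4-dimethyl-2-oxooxolan-3-yl (3Z)-3-[(tert-butyldimethylsilyl)oxy]-2-diazo-5-(2-methyl-1,3-dioxolan-2-yl)pent-3-enoate | CC1(C)COC(=O)[C@@H]1OC(=O)C(=[N+]=[N-])/C(O[Si](C)(C)C(C)(C)C)=C/CC2(C)OCCO2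
F4 | step 7 | (3R)-4,4-dimethyl-2-oxooxolan-3-yl (6S,7R)-1-[(tert-butyldimethylsilyl)oxy]-5-methyl-7-[(2-methyl-1,3-dioxolan-2-yl)methyl]-6-[(triisopropylsilyl)ethynyl]cyclohepta-1,4-diene-2-carboxylate | CC2(OCCO2)C[C@H]1C(O[Si](C)(C)C(C)(C)C)=C(C(=O)O[C@H]3C(=O)OCC3(C)C)CC=C(C)[C@H]1C#C[Si](C(C)C)(C(C)C)C(C)C
F5 | step 11 | 3-{(5R,6S,7R)-1-[(tert-butyldimethylsilyl)oxy]-2-{[(tert-butyldimethylsilyl)oxy]methyl}-5-methyl-7-[(2-methyl-1,3-dioxolan-2-yl)methyl]-6-[(triisopropylsilyl)ethynyl]cyclohept-1-en-5-yl}propanal | CC2(OCCO2)C[C@H]1C(O[Si](C)(C)C(C)(C)C)=C(CO[Si](C)(C)C(C)(C)C)CC[C@](C)(CCC=O)[C@H]1C#C[Si](C(C)C)(C(C)C)C(C)C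
F6 | step 11 | (5S,6S,7R)-1-[(tert-butyldimethylsilyl)oxy]-2-{[(tert-butyldimethylsilyl)oxy]methyl}-5-methyl-5-(4-methylpent-3-en-1-yl)-7-[(2-methyl-1,3-dioxolan-2-yl)methyl]-6-[(triisopropylsilyl)ethynyl]cyclohept-1-ene | CC2(OCCO2)C[C@H]1C(O[Si](C)(C)C(C)(C)C)=C(CO[Si](C)(C)C(C)(C)C)CC[C@](C)(CCC=C(C)C)[C@H]1C#C[Si](C(C)C)(C(C)C)C(C)C
F7 | step 13 | (5S,6S,7R)-2-(hydroxymethyl)-5-methyl-5-(4-methylpent-3-en-1-yl)-7-(2-oxopropyl)-6-[(Z)-2-(4,4,5,5-tetramethyl-1,3,2-dioxaborolan-2-yl)ethenyl]cyclohept-2-en-1-one | CC(=O)C[C@H]1C(=O)C(CO)=CC[C@](C)(CCC=C(C)C)[C@H]1/C=C\B2OC(C)(C)C(C)(C)O2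
F8 | step 13 | potassium trifluoro{(Z)-2-[(5S,6S,7R)-2-(hydroxymethyl)-5-methyl-5-(4-methylpent-3-en-1-yl)-1-oxo-7-(2-oxopropyl)cyclohept-2-en-6-yl]ethenyl}borate | CC(=O)C[C@H]1C(=O)C(CO)=CC[C@](C)(CCC=C(C)C)[C@H]1/C=C\[B-](F)(F)F.[K+]
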